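4 questions stand on this flask, and one dimensionless number carries my reckoning of its target.

| setting | alpha | zeta | flask |
|---|---|---|---|
| solid substrate | 0.80 M | 0.80 M | 0.80 M |
| partner | 0.56 M | 0.56 M | 0.560 M |
| second substrate | 1.6 M | 0.80 M | 1.60 M |
| third substrate | 0.16 M | 0.16 M | 0.160 M |
| remark | the very flask that is asked about, followed so far | run made earlier |  |
| time |  |  | 2.0 h |

| run | time / min | target / % | starting material / % | solid substrate / % |
|---|---|---|---|---|
| alpha | 3.00 | 0.1 | 1.0 | 99.6 |
| alpha | 10.0 | 1.0 | 2.0 | 97.1 |
| alpha | 15.0 | 0 | 2.6 | 97.4 |
| alpha | 25.0 | 0.3 | 4.3 | 94.0 |
| alpha | 40.0 | 1.2 | 7.1 | 91.7 |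
| alpha | 50.0 | 1.1 | 9.0 | 90.2 |
| alpha | 60.0 | 1.8 | 11.1 | 87.2 |
| zeta | 5.00 | 0.3 | 1.6 | 98.4 |
| zeta | 12.0 | 0 | 2.1 | 97.9 |
| zeta | 25.0 | 0.9 | 5.3 | 94.4 |
| zeta | 40.0 | 1.9 | 6.9 | 91.8 |
| zeta | 50.0 | 2.4 | 10.0 | 89.0 |
| zeta | 60.0 | 2.6 | 10.8 | 87.5 |
| zeta | 80.0 | 3.3 | 13.3 | 84.2 |

(each reading ± 0.5 percentage points)

- solid, in amounts per volume of the solution: solid substrate
- at the start none of the solid substrate is in solution
- starting material is what solid substrate becomes in solution
- starting material means what is dissolved; the solid is not counted in it

- target at 2.0 h, in percent of the solid substrate charged
- concentration of starting material in solution at 12 min, in percent of saturation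
- the change that raises the amount of target at 2.0 h, in percent of the solid substrate charged most ("none" if none brings more than 2 percentage points) (Monday's / Saturday's / Wednesday's / none)
- amount of target at 2.0 h, in percent of the solid substrate charged, after Saturday's

- Monday's: doubling the solubility of the solid substrate, all else as stated
- Saturday's: doubling the amount of partner, all else as stated
- Wednesday's: doubling the dissolution coefficient of the solid substrate, all else as stated

The alpha run has this flask's recipe. I pool its last 3 readings, replacing a noisy curve by its mean: target over target plus starting material comes to 13.1%. I call this part of the dissolved material that has become target the capture share.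

Is one number enough? In the zeta run the share reads 18.7% at 25.0 min and 40.0 min, and 19.6% later. That is flat within the scatter, but higher than in alpha, so I carry the share as a number for fixed charges of second substrate, third substrate and partner.

Extending alpha's dissolved material in a straight line gives 25.8% of the charge at 2.0 h, so I expect 3.38% target. I expect Monday's and Wednesday's to act on the dissolved amount and Saturday's on the share, and doubling either factor gives 6.76%. The share reads lower in alpha than in zeta, with more second substrate in alpha, which looks like competition for partner, so I lean to Saturday's.

The forecast gives 5%, more than my figure, then 3% of saturation, Saturday's and 9%, holding: “Doubling partner likely about doubles the rate”.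

The flask gives 3.33%, 5.65% of saturation, Saturday's with a gain of 4.7 percentage points, and 8.05% after it. Each forecast value stands within its margin.

    second substrate + partner → second product (k = 0.0103 /M/min)
    third substrate + partner → third product (k = 0.243 /M/min)
    starting material + partner → target (k = 0.0217 /M/min)
    solid substrate ⇌ starting material, rate k4*(cs4 - [starting material]) while solid is left; crystals form when [starting material] > cs4 (solubility = 0.370 M, k = 0.00511 /min)

At 2.00 h this flask makes starting material 6.46 times faster than it uses it up, each step taken net. There 18.7% starting material stands beside 3.33% target, a capture share of 15.1%. In the neighbour with 0.20 M of solid substrate and the same other charges, 88.1% of its charge has left the solid, and my share from alpha turns that into 11.5% target. That neighbour gives 13.3% beside 74.7% starting material, a share of 15.1%.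

The readings were computed with constants of no real substance, noise included.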